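**Retrosynthetic overview**
- Target 14 ← threefold electrophilic bromination (C2, C5, C6) of catechol 13 ← double C–B to C–O oxidation of the 3,4-diborylarene 12.
- 12 ← [4+2] cycloaddition / CO2 extrusion between 5-(methylsulfonylmethyl)-2-pyrone 5 and bis(pinacolatoboryl)acetylene 10.
- Feature used: the adjacent hydroxyls on ring carbons C3 and C4 sit on the two carbons of one symmetric C2 dienophile (boron later becomes oxygen). Ring carbons C5, C6, C1 and C2 are pyrone C3, C4, C5 and C6, with pyrone C5 carrying the CH2SO2Me arm.
- 5 ← coumalic acid (CO2H → CH2OH → CH2Br → CH2SO2Me); 10 ← trichloroethylene via dilithioacetylene and two equivalents of an isopropoxyboronate.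
- Ring order: the benzene ring is the only ring built, and it is closed in the key step; every other step is a functional-group change.

Key step: step 5

Remark on the chemistry: ring numbering used throughout is C1 (CH2SO2Me), C2 (Br), C3 and C4 (OH), C5 and C6 (Br). The target is achiral, so no stereocentre has to be set.

**Step 1**
Reactants: 1 coumalic acid (2-oxo-2H-pyran-5-carboxylic acid)
Product: 2 5-(hydroxymethyl)-2H-pyran-2-one
Conditions: BH3·THF (1.5 equiv), THF, 0 °C to rt; MeOH quench, evaporation
Reagents that add atoms: none
Why: Chemoselective borane reduction, in which the electrophilic hydride reduces the free carboxylic acid through its acyloxyborane much faster than it touches the conjugated lactone carbonyl or the electron-poor ring alkenes, should stop at the primary alcohol.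

**Step 2**
Reactants: 2 5-(hydroxymethyl)-2H-pyran-2-one
Product: 3 5-(bromomethyl)-2H-pyran-2-one
Conditions: CBr4, PPh3, CH2Cl2, 0 °C to rt
Reagents that add atoms: carbon tetrabromide, BrC(Br)(Br)Br
Why: The Appel reaction converts the primary, allylic-type alcohol into the bromide under neutral conditions that should leave the base- and nucleophile-sensitive pyrone intact.

**Step 3**
Reactants: 3 5-(bromomethyl)-2H-pyran-2-one; 4 sodium methanesulfinate (MeSO2Na)
Product: 5 5-(methylsulfonylmethyl)-2H-pyran-2-one
Conditions: DMF, rt
Reagents that add atoms: none
Why: SN2 S-alkylation of the soft, non-basic sulfinate at the activated primary bromide should give the sulfone without lactone opening, and any SN2′ adduct at pyrone C6 should revert because sulfinate leaves readily from that acetal-type carbon.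

**Step 4**
Reactants: 6 trichloroethylene; 7 2-isopropoxy-4,4,5,5-tetramethyl-1,3,2-dioxaborolane (2 equiv in all)
Product: 10 1,2-bis(4,4,5,5-tetramethyl-1,3,2-dioxaborolan-2-yl)ethyne, via dilithioacetylene 8 (not isolated), via dilithium ethynediylbis(isopropoxyborate) complex 9 (not isolated)
Conditions: n-BuLi (3 equiv), Et2O, −78 °C to rt; then 7 (2 equiv), THF, −78 °C to rt; then HCl in Et2O (2 equiv), −78 °C to rt
Reagents that add atoms: 2-isopropoxy-4,4,5,5-tetramethyl-1,3,2-dioxaborolane (second equivalent of 7), CC(C)OB1OC(C)(C)C(C)(C)O1
Why: Deprotonation and β-elimination of trichloroethylene to dichloroacetylene followed by twofold chlorine–lithium exchange gives dilithioacetylene, each carbanion end of which takes up one molecule of the isopropoxyboronate to give the bis-ate complex, and collapse of that complex with anhydrous HCl (loss of two isopropoxides) is the standard alkynylboronate synthesis.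

**Step 5**
Reactants: 5 5-(methylsulfonylmethyl)-2H-pyran-2-one; 10 1,2-bis(4,4,5,5-tetramethyl-1,3,2-dioxaborolan-2-yl)ethyne
Product: 12 3,4-bis(pinacolatoboryl)benzyl methyl sulfone, via oxabicyclooctadienone adduct 11 (not isolated)
Conditions: 10 (1.5 equiv), 1,2-dichlorobenzene, 180 °C, sealed tube, argon
Reagents that add atoms: none
Why: The pyrone acts as the 4π component through C3=C4–C5=C6 and the diborylalkyne as the 2π component in a thermal, concerted, suprafacial [4+2] cycloaddition that joins pyrone C6 and C3 to the two alkyne carbons (the C2–C3 and C4–C5 bonds of the final ring) and gives the 2-oxabicyclo[2.2.2]octadienone 11. Under the same heating 11 should lose CO2 by an irreversible retro-[4+2] reaction, which delivers the benzene ring directly at the aromatic oxidation level. The closest known reaction type is the thermal Diels–Alder/retro-Diels–Alder benzannulation of 2-pyrones with alkynylboronic esters to arylboronic esters. The carbocycle is therefore closed by intermolecular cycloaddition, both ring bonds forming in one step, followed by cycloreversion; the two bridgehead stereocentres of racemic 11 vanish on aromatisation, so no stereocentre has to be controlled. No regioselectivity is needed because both alkyne carbons carry the same Bpin group, so either orientation gives the same 3,4-diborylated arene with CH2SO2Me on the carbon that was pyrone C5. The one selectivity required is cycloaddition outpacing thermal self-reaction of the pyrone, which excess alkyne, high concentration and the absence of base or nucleophiles should secure.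

**Step 6**
Reactants: 12 3,4-bis(pinacolatoboryl)benzyl methyl sulfone
Product: 13 3,4-dihydroxybenzyl methyl sulfone (4-(methylsulfonylmethyl)benzene-1,2-diol)
Conditions: KHSO5 (as Oxone, 2KHSO5·KHSO4·K2SO4, 2.2 equiv KHSO5), acetone/H2O, 0 °C to rt; aq NaHSO3 work-up
Reagents that add atoms: potassium peroxymonosulfate (KHSO5), [K+].[O-]S(=O)(=O)OO
Why: Ipso-hydroxylation of arylboronic esters by peroxymonosulfate (peroxide addition to boron, 1,2-aryl shift from B to O with retention of ring position, hydrolysis) is fast at room temperature and runs at acidic pH, where the catechol should not autoxidise, and the bisulfite work-up should return any o-quinone to the catechol.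

**Step 7**
Reactants: 13 3,4-dihydroxybenzyl methyl sulfone
Product: 14 2,3,6-tribromo-4,5-dihydroxybenzyl methyl sulfone (3,4,6-tribromo-5-(methylsulfonylmethyl)benzene-1,2-diol), the target
Conditions: Br2 (3.3 equiv), AcOH, rt to 50 °C, dark; aq NaHSO3 work-up
Reagents that add atoms: bromine, BrBr
Why: Electrophilic aromatic bromination should substitute all three free positions, since C2 and C5 are ortho and C6 is para to a hydroxyl of the strongly activated catechol, while the ionic conditions in the dark leave the sulfonyl-flanked methylene untouched.

**Compound list**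
1 | coumalic acid (2-oxo-2H-pyran-5-carboxylic acid) | O=C(O)c1ccc(=O)oc1 | starting material
2 | 5-(hydroxymethyl)-2H-pyran-2-one | OCc1ccc(=O)oc1 | intermediate
3 | 5-(bromomethyl)-2H-pyran-2-one | BrCc1ccc(=O)oc1 | intermediate
4 | sodium methanesulfinate | CS(=O)[O-].[Na+] | starting material
5 | 5-(methylsulfonylmethyl)-2H-pyran-2-one | CS(=O)(=O)Cc1ccc(=O)oc1 | intermediate
6 | trichloroethylene | ClC=C(Cl)Cl | starting material
7 | 2-isopropoxy-4,4,5,5-tetramethyl-1,3,2-dioxaborolane | CC(C)OB1OC(C)(C)C(C)(C)O1 | starting material
8 | dilithioacetylene | [Li]C#C[Li] | intermediate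
9 | dilithium ethynediylbis(isopropoxyborate) complex (each boron bears pinacolate, isopropoxide and the alkynyl carbon) | [Li+].[Li+].CC(C)O[B-]1(OC(C)(C)C(C)(C)O1)C#C[B-]2(OC(C)C)OC(C)(C)C(C)(C)O2 | intermediate
10 | 1,2-bis(4,4,5,5-tetramethyl-1,3,2-dioxaborolan-2-yl)ethyne | CC1(C)OB(C#CB2OC(C)(C)C(C)(C)O2)OC1(C)C | intermediate
11 | racemic 7-(methylsulfonylmethyl)-5,6-bis(4,4,5,5-tetramethyl-1,3,2-dioxaborolan-2-yl)-2-oxabicyclo[2.2.2]octa-5,7-dien-3-one (one enantiomer drawn) | O=C1O[C@H]2C(CS(C)(=O)=O)=C[C@@H]1C(B3OC(C)(C)C(C)(C)O3)=C2B4OC(C)(C)C(C)(C)O4 | intermediate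
12 | 3,4-bis(pinacolatoboryl)benzyl methyl sulfone | CS(=O)(=O)Cc1ccc(B2OC(C)(C)C(C)(C)O2)c(B2OC(C)(C)C(C)(C)O2)c1 | intermediate
13 | 3,4-dihydroxybenzyl methyl sulfone | CS(=O)(=O)Cc1ccc(O)c(O)c1 | intermediate
14 | 2,3,6-tribromo-4,5-dihydroxybenzyl methyl sulfone | CS(=O)(=O)Cc1c(Br)c(O)c(O)c(Br)c1Br | target

**Step count**
Total steps: 7. Longest linear sequence: 6 steps (steps 1, 2, 3, 5, 6, 7); the alkyne branch (step 4) joins at step 5.

**Steps most likely to fail**

Step 5. The bulky, twofold-borylated alkyne may add too slowly to the unactivated pyrone, so thermal self-condensation of the pyrone or protodeboronation at 180 °C could take over. The fallback gives up the benzannulation and uses a preformed arene. It sets out from sodium methanesulfinate 4: SN2 alkylation with commercial 3,4-bis(benzyloxy)benzyl chloride in DMF at rt should give 3,4-bis(benzyloxy)benzyl methyl sulfone F1. Hydrogenolysis of both benzyl ethers (H2, Pd/C, palladium metal on carbon, EtOAc/MeOH, rt) then returns to the route at catechol 13.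

Step 1. Borane may also attack the lactone carbonyl or hydroborate the ring alkenes, and the small polar alcohol may be lost on isolation. The fallback sets out from coumalic acid 1: SOCl2 at reflux should give 2-oxo-2H-pyran-5-carbonyl chloride F2. Reduction with LiAlH(OtBu)3 (2.2 equiv, THF, −78 to 0 °C), a hindered hydride that reduces acid chlorides and aldehydes but not lactones, returns to the route at alcohol 2.

Step 7. Oxidation of the catechol to an o-quinone by bromine may compete with ring substitution, and the third bromination at C2, between the CH2SO2Me arm and a hydroxyl, may stall. The fallback sets out from catechol 13: double O-methylation (MeI, K2CO3, acetone, reflux) should give 3,4-dimethoxybenzyl methyl sulfone F3, which cannot form a quinone. Exhaustive Lewis-acid bromination (excess Br2, Fe powder, CH2Cl2, reflux) should give 2,3,6-tribromo-4,5-dimethoxybenzyl methyl sulfone F4. Cleavage of both methyl ethers with BBr3 (CH2Cl2, −78 °C to rt) returns to the route at target 14.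

**Further compounds**
F1 | step 5 | 3,4-bis(benzyloxy)benzyl methyl sulfone | CS(=O)(=O)Cc1ccc(OCc2ccccc2)c(OCc2ccccc2)c1
F2 | step 1 | 2-oxo-2H-pyran-5-carbonyl chloride | O=C(Cl)c1ccc(=O)oc1
F3 | step 7 | 3,4-dimethoxybenzyl methyl sulfone | COc1ccc(CS(C)(=O)=O)cc1OC
F4 | step 7 | 2,3,6-tribromo-4,5-dimethoxybenzyl methyl sulfone | COc1c(OC)c(Br)c(CS(C)(=O)=O)c(Br)c1Br
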